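In this flask the catalyst could not turn over more than 24.2 times: each turn takes one reagent, and 0.150 M of reagent faced 6.2 mM of catalyst. I called that ratio, c(reagent)/c(catalyst), the turnover budget; reagent is the limiting reagent here.

| setting | east | south-west | flask |
|---|---|---|---|
| starting material | 0.25 M | 0.25 M | 0.25 M |
| reagent | 0.15 M | 0.15 M | 0.150 M |
| second substrate | 0.25 M | 0.25 M | 0.250 M |
| catalyst | 4.2 mM | 9.3 mM | 6.2 mM |
| remark | run made earlier | run made earlier |  |
| time |  |  | 20 h |

| run | time / h | target / % | starting material / % |
|---|---|---|---|
| east | 0.250 | 14 | 66 |
| east | 1.00 | 23 | 30 |
| east | 5.00 | 13 | 9 |
| east | 20.0 | 3 | 3 |
| south-west | 0.250 | 23 | 55 |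
| south-west | 1.00 | 27 | 26 |
| south-west | 5.00 | 13 | 9 |
| south-west | 20.0 | 0 | 1 |

(each reading ± 1.5 percentage points)

- percentages count the starting material that a species holds: one homo dimer or side product counts as two
- the earlier runs were read with a standard deviation of 1.5 percentage points
- what may be going on: 2 starting material -> homo dimer; starting material + reagent + catalyst -> catalyst + target; starting material + target -> side product; target -> over-reaction product; second substrate + reagent + catalyst -> catalyst + second product

- the moment within 20 h at which there is most target
- the amount of target, in percent of the starting material charged, at that time
- earliest time at which at least nineteen twentieths of that best amount are there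
- latest time at which they still are

I took the settings one at a time. At a fixed catalyst charge, a larger reagent charge raises the budget in proportion, but the east and south-west runs both held 0.15 M, so they showed nothing of it. Each second product costs a turn from the same budget, and no reading counts those turns. Catalyst was the setting the runs did turn: the budget fell from 35.7 in the east run to 16.1 in the south-west run, so I expected it to be spent sooner there. Their first readings gave the pace, in target turns per catalyst per hour, and I left the uncounted second-product turns out of it:

east: 33.3 /h

south-west: 24.7 /h

mean, for this flask: 29.0 /h

budget / pace: 0.833 h

The same division gave 1.07 h for the east run, whose highest reading stood at 1.00 h. So I expected the top of this flask near 0.833 h, with a height between the runs' highest readings, 23% and 27%.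

The forecast said “a flat peak near 0.9 h at about 26%”, with 0.9 h, 25.8% and a window from 0.58 h to 1.4 h.

The flask gave 26.8% at 0.938 h, with the window open from 0.572 h to 1.51 h. My one division came 0.105 h early, and the height lay between the two readings.

    2 starting material → homo dimer (k = 0.0420 /M/min)
    starting material + reagent + catalyst → catalyst + target (k = 25.0 /M²/min)
    starting material + target → side product (k = 0.0210 /M/min)
    target → over-reaction product (k = 0.00310 /min)
    second substrate + reagent + catalyst → catalyst + second product (k = 7.70 /M²/min)

The budget can be audited at 20.0 h, when this flask held 0% of its reagent. Second product had taken 8.82 turns, leaving 15.4 for target, and 10.8 turns stood together as target at the best time. The neighbouring flask with 0.025 M of catalyst had a budget of 6.00. Second product took 1.77 turns there, leaving 4.23 for target, and its best amount of 36.6% held 3.66 of them.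

Readings and results come from a simulation for substances that don't exist; the scatter is artificial.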